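A solid substrate at 2.0 M and a coupling partner at 2.10 M look like a matched pair that will use each other up, and in this flask that look was a trap. I wrote this note for whoever took over the bench.

solid substrate 2.0 M; coupling partner 2.10 M; catalyst 2.2 mM; time 20 min

    starting material + catalyst ⇌ catalyst + intermediate (K1 = 0.35, k1 = 5.3 M⁻¹ s⁻¹)
    coupling partner + catalyst + intermediate → catalyst + target (k2 = 0.45 M⁻² s⁻¹)
    solid substrate ⇌ starting material, rate k3*(cs3 - [starting material]) while solid is left; crystals form when [starting material] > cs3 (cs3 = 0.47 M, k3 = 0.0077 s⁻¹)
    intermediate → side product (k4 = 0.058 s⁻¹)

- as a solid, counted per litre of solution: solid substrate
- at the start none of the solid substrate is in solution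
- what has only dissolved of solid substrate counts as not reacted
- run time (flask): 20 min

- part of the solid substrate that has turned into other species by 20 min (what has only dissolved does not count)
- target at 20 min, in percent of the solid substrate charged
- side product at 20 min, in percent of the solid substrate charged

The flask started with undissolved solid, coupling partner and a little catalyst. I wrote the balance of the solid substrate, the limiting reagent, since its charge was the smaller. Whatever of it became product had first passed through the intermediate, which had two exits. With partner and catalyst as charged, coupling took intermediate at 0.00208 s⁻¹, while loss to side product ran far faster, at 0.058 s⁻¹, and the two rates gave 3.46%. That number is the target share, the coupling rate over the sum of both exit rates. The partner stood to lose 0.0692 M, hardly any of its charge, so I kept its charged value in the reckoning. I told the next person to expect that split in what had left the intermediate, and not to lower the catalyst, because coupling was far slower than the loss to side product, so that with the partner held the share falls nearly in proportion to the catalyst. My reckoning stopped there and gave no clock for the solid.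

The forecast gave 96% converted, 3.3% target and 92.4% side product, “leaving only a few percent of the substrate still dissolved or as intermediate”. Its target figure was in percent of the charge, and my share was in percent of what left the intermediate.

This flask gave 96.0% converted, 3.25% target and 92.2% side product, so target made up 3.40% of the two products, against my 3.46%. A neighbouring flask was charged with 8.8 × 10⁻⁴ M of catalyst, all else as in the recipe. The same reckoning put its coupling at 8.32 × 10⁻⁴ s⁻¹ and its target share at 1.41%. At 20 min that neighbouring flask held 0.925% target and 64.8% side product, which made target 1.41% of the two products, and 17.6% of its solid substrate was still undissolved.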